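**Strategy**

Labdane numbering is used throughout. Ring A (C1–C5, C10) is annulated onto a preformed ring B by a formal [3+3] process that exploits the 1,3-relationship of C1 and C5 across the quaternary C10: both carbons are stored as the C1–C5 bond of a cyclopropane fused to ring B and activated by a temporary C6 ketone. In one flask, nickel-catalysed ring opening joins C1 to C2 of a 3-methoxy-3-methylbutylzinc reagent and releases C5 as a silyl enol ether, which then captures the tertiary C4 cation. The precursor is a bicyclo[4.1.0]heptan-2-one made from a quinone monoketal; the side chain is attached last by B-alkyl Suzuki coupling.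

Key step: step 7

Remark (assumption): in the 6-oxo-4,4,10-trimethyldecalin 13 the trans ring fusion is taken to be thermodynamically preferred, so that C5 can be set by base equilibration.

**Route**

Step 1
Reactants: 1 4-methoxy-2-methylphenol
Product: 2 4,4-dimethoxy-2-methylcyclohexa-2,5-dien-1-one
Conditions: PhI(OAc)2, MeOH, 0 °C
Reagents that add atoms: methanol, CO
Why: Iodine(III)-mediated oxidative dearomatisation of a p-methoxyphenol in methanol should give the quinone monoketal, methanol adding at the methoxy-bearing para carbon.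

Step 2
Reactants: 2 4,4-dimethoxy-2-methylcyclohexa-2,5-dien-1-one
Product: 3 4,4-dimethoxy-2-methylcyclohex-2-en-1-one
Conditions: H2 (1 atm), RhCl(PPh3)3 (cat.), benzene, rt
Reagents that add atoms: none
Why: Homogeneous hydrogenation with Wilkinson's catalyst should reduce the unhindered disubstituted enone C=C selectively over the trisubstituted, methyl-bearing one.

Step 3
Reactants: 3 4,4-dimethoxy-2-methylcyclohex-2-en-1-one
Product: 4 (S)-4,4-dimethoxy-2-methylcyclohex-2-en-1-ol
Conditions: (R)-Me-CBS (cat.), BH3·SMe2, THF, −30 °C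
Reagents that add atoms: none
Why: Corey–Bakshi–Shibata reduction under catalyst control (alkenyl arm as the large group) should set the S carbinol centre, the future C9, which later relays its chirality to C10.

Step 4
Reactants: 4 (S)-4,4-dimethoxy-2-methylcyclohex-2-en-1-ol
Product: 6 (1S,5S,6R)-5-hydroxy-6-methylbicyclo[4.1.0]heptan-2-one, via ketal carbinol 5 (not isolated)
Conditions: Et2Zn, CH2I2, CH2Cl2, 0 °C to rt; then PPTS, acetone–H2O, rt
Reagents that add atoms: diiodomethane, ICI; water, O
Why: Hydroxyl-directed Simmons–Smith cyclopropanation (Furukawa reagent) should deliver CH2 syn to the zinc alkoxide, which fixes C10 (R) from the carbinol centre, and mild acid then hydrolyses the dimethyl ketal to the cyclopropyl ketone.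

Step 5
Reactants: 7 3-methoxy-3-methylbutan-1-ol
Product: 8 1-bromo-3-methoxy-3-methylbutane
Conditions: CBr4, PPh3, CH2Cl2, 0 °C
Reagents that add atoms: carbon tetrabromide, BrC(Br)(Br)Br
Why: Appel bromination of the primary alcohol under neutral conditions should leave the acid-labile tertiary methyl ether intact.

Step 6
Reactants: 8 1-bromo-3-methoxy-3-methylbutane
Product: 9 (3-methoxy-3-methylbutyl)zinc bromide (THF solution, used directly)
Conditions: Zn dust, I2 (cat.), LiCl, THF, 50 °C
Reagents that add atoms: zinc, [Zn]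
Why: LiCl-promoted direct insertion of zinc into the primary C–Br bond should give the alkylzinc bromide, the tertiary ether being inert to zinc.

Step 7
Reactants: 6 (1S,5S,6R)-5-hydroxy-6-methylbicyclo[4.1.0]heptan-2-one; 9 (3-methoxy-3-methylbutyl)zinc bromide
Product: 13 (4S,4aR,8aR)-4-hydroxy-4a,8,8-trimethyloctahydronaphthalen-1(2H)-one, via silyl ether 10 (not isolated), via silyl enol ether 11 (not isolated), via cis-fused ketone 12 (not isolated)
Conditions: TMSCl (3.5 equiv), Et3N, THF, 0 °C; then 9 (1.5 equiv), NiBr2·glyme (10 mol %), 2,2′:6′,2″-terpyridine (10 mol %), rt; filtered and concentrated under Ar, CH2Cl2, TiCl4, −78 to −40 °C; then NaOMe, MeOH, rt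
Reagents that add atoms: none
Why: Proposed new method: terpyridine-ligated nickel should insert into the exocyclic C1–C5 bond of the silylated cyclopropyl ketone 10, alkyl transfer from zinc and C(sp3)–C(sp3) reductive elimination then form C1–C2 while TMSCl traps the enolate as the Δ5(6) silyl enol ether 11, and TiCl4 finally ionises the tertiary methyl ether so that C5 of this enol ether attacks the C4 cation and forms C4–C5. The closest known reaction types are the nickel/terpyridine ring-opening 1,3-difunctionalisation of cyclopropyl ketones with organozinc reagents and TMSCl and the Lewis-acid-mediated α-tert-alkylation of silyl enol ethers (SN1); their merger into a one-flask formal [3+3] annulation with a 1,3-ambiphilic zinc reagent is the part not yet shown. Ring A closes in a 6-(enolexo) mode, the enol carbon C5 adding to the planar tertiary cation through a chair-like six-membered transition state. C10 is carried over unchanged from 6, whereas C5 is formed on the face of the tether (cis-fused 12) and, being α to the C6 ketone, is then equilibrated by NaOMe to the trans-fused ketone with C1 and C4 both equatorial on ring B, the C9 silyl ether being methanolysed at the same time. The step needs cleavage of C5–C1 and not of C5–C10, which orbital overlap with the carbonyl and the unhindered CH2 terminus should secure, and alkylation at C5 and not at C7, which is secured because ring opening delivers only the Δ5(6) enol ether.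

Step 8
Reactants: 13 (4S,4aR,8aR)-4-hydroxy-4a,8,8-trimethyloctahydronaphthalen-1(2H)-one
Product: 14 (1S,4aR,8aR)-5,5,8a-trimethyldecahydronaphthalen-1-ol
Conditions: N2H4·H2O, KOH, diethylene glycol, 130 °C then 200 °C
Reagents that add atoms: none
Why: Wolff–Kishner reduction (Huang–Minlon) should remove the activating C6 carbonyl, the base-stable C9 alcohol surviving and C5 staying in the thermodynamically favoured trans series.

Step 9
Reactants: 14 (1S,4aR,8aR)-5,5,8a-trimethyldecahydronaphthalen-1-ol
Product: 15 (4aR,8aR)-5,5,8a-trimethyloctahydronaphthalen-1(2H)-one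
Conditions: Dess–Martin periodinane, NaHCO3, CH2Cl2, rt
Reagents that add atoms: none
Why: Dess–Martin oxidation should convert the hindered secondary alcohol into the C9 ketone without touching the ring-fusion centres.

Step 10
Reactants: 15 (4aR,8aR)-5,5,8a-trimethyloctahydronaphthalen-1(2H)-one
Product: 16 (4aR,8aR)-2,5,5,8a-tetramethyloctahydronaphthalen-1(2H)-one (mixture of C2 epimers)
Conditions: LDA, THF, −78 °C; MeI, −78 to 0 °C
Reagents that add atoms: iodomethane, CI
Why: Enolate methylation can occur only at C8 because C10 is quaternary, and the new C8 centre is of no consequence since it becomes sp2 in the next step.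

Step 11
Reactants: 16 (4aR,8aR)-2,5,5,8a-tetramethyloctahydronaphthalen-1(2H)-one
Product: 17 (4aR,8aR)-2,5,5,8a-tetramethyl-3,4,4a,5,6,7,8,8a-octahydronaphthalen-1-yl trifluoromethanesulfonate
Conditions: LDA, THF, −78 to 0 °C; PhNTf2, 0 °C to rt
Reagents that add atoms: N-phenylbis(trifluoromethanesulfonimide), O=S(=O)(N(c1ccccc1)S(=O)(=O)C(F)(F)F)C(F)(F)F
Why: O-Triflation of the only possible enolate should give the tetrasubstituted enol triflate that fixes the C8=C9 double bond, as is routine for 2,2,6-trimethylcyclohexanone.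

Step 12
Reactants: 18 (R)-2,2-dimethyl-1,3-dioxolane-4-carbaldehyde
Product: 19 (S)-4-ethynyl-2,2-dimethyl-1,3-dioxolane
Conditions: dimethyl (1-diazo-2-oxopropyl)phosphonate, K2CO3, MeOH, 0 °C to rt
Reagents that add atoms: dimethyl (1-diazo-2-oxopropyl)phosphonate, CC(=O)C(=[N+]=[N-])P(=O)(OC)OC
Why: Ohira–Bestmann (Seyferth–Gilbert) homologation should give the terminal alkyne under conditions mild enough to retain the α-alkoxy stereocentre, the future C14, whose descriptor changes from R to S through priorities only.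

Step 13
Reactants: 19 (S)-4-ethynyl-2,2-dimethyl-1,3-dioxolane
Product: 20 (S)-4-(buta-1,3-dien-2-yl)-2,2-dimethyl-1,3-dioxolane
Conditions: ethylene (1 atm), Grubbs II (5 mol %), CH2Cl2, rt
Reagents that add atoms: ethylene, C=C
Why: Ethylene–alkyne cross-enyne metathesis should convert the terminal alkyne into the 2-substituted 1,3-diene that carries C11, C12, C13 and C16.

Step 14
Reactants: 17 (4aR,8aR)-2,5,5,8a-tetramethyl-3,4,4a,5,6,7,8,8a-octahydronaphthalen-1-yl trifluoromethanesulfonate; 20 (S)-4-(buta-1,3-dien-2-yl)-2,2-dimethyl-1,3-dioxolane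
Product: 22 (4S)-2,2-dimethyl-4-{4-[(4aR,8aR)-2,5,5,8a-tetramethyl-3,4,4a,5,6,7,8,8a-octahydronaphthalen-1-yl]but-1-en-2-yl}-1,3-dioxolane, via alkylborane 21 (not isolated)
Conditions: 20, 9-BBN (1.05 equiv), THF, 0 °C to rt; then 17, Pd(dppf)Cl2 (10 mol %), AsPh3, K3PO4, DMF–H2O, 50 °C
Reagents that add atoms: none
Why: 9-BBN should hydroborate only the monosubstituted vinyl terminus of the diene (anti-Markovnikov, as with myrcene), and B-alkyl Suzuki–Miyaura coupling of the resulting alkylborane with the enol triflate then forms C9–C11.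

Step 15
Reactants: 22 (4S)-2,2-dimethyl-4-{4-[(4aR,8aR)-2,5,5,8a-tetramethyl-3,4,4a,5,6,7,8,8a-octahydronaphthalen-1-yl]but-1-en-2-yl}-1,3-dioxolane
Product: 23 (2S)-3-methylidene-5-[(4aR,8aR)-2,5,5,8a-tetramethyl-3,4,4a,5,6,7,8,8a-octahydronaphthalen-1-yl]pentane-1,2-diol
Conditions: AcOH–H2O (4:1), 40 °C
Reagents that add atoms: none
Why: Mild acid-catalysed acetonide hydrolysis should free the diol without isomerising either alkene.

Step 16
Reactants: 23 (2S)-3-methylidene-5-[(4aR,8aR)-2,5,5,8a-tetramethyl-3,4,4a,5,6,7,8,8a-octahydronaphthalen-1-yl]pentane-1,2-diol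
Product: 24 (2S)-3-methylidene-5-[(4aR,8aR)-2,5,5,8a-tetramethyl-3,4,4a,5,6,7,8,8a-octahydronaphthalen-1-yl]pentane-1,2-diyl diacetate (CNP0227767.1)
Conditions: Ac2O, pyridine, DMAP (cat.), CH2Cl2, rt
Reagents that add atoms: acetic anhydride, CC(=O)OC(C)=O
Why: DMAP-catalysed acetylation of the primary and the secondary allylic hydroxyl should give the diacetate without affecting the C14 stereocentre.

**Compound list**

1 | 4-methoxy-2-methylphenol | COc1ccc(O)c(C)c1 | starting material
2 | 4,4-dimethoxy-2-methylcyclohexa-2,5-dien-1-one | COC1(OC)C=CC(=O)C(C)=C1 | intermediate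
3 | 4,4-dimethoxy-2-methylcyclohex-2-en-1-one | COC1(OC)CCC(=O)C(C)=C1 | intermediate
4 | (S)-4,4-dimethoxy-2-methylcyclohex-2-en-1-ol | COC1(OC)CC[C@H](O)C(C)=C1 | intermediate
5 | (1R,2S,6S)-5,5-dimethoxy-1-methylbicyclo[4.1.0]heptan-2-ol (OH syn to the cyclopropane CH2) | COC1(OC)CC[C@H](O)[C@]2(C)C[C@H]12 | intermediate
6 | (1S,5S,6R)-5-hydroxy-6-methylbicyclo[4.1.0]heptan-2-one | O=C1CC[C@H](O)[C@]2(C)C[C@H]12 | intermediate
7 | 3-methoxy-3-methylbutan-1-ol | COC(C)(C)CCO | starting material
8 | 1-bromo-3-methoxy-3-methylbutane | COC(C)(C)CCBr | intermediate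
9 | (3-methoxy-3-methylbutyl)zinc bromide | COC(C)(C)CC[Zn]Br | intermediate
10 | (1S,5S,6R)-6-methyl-5-(trimethylsilyloxy)bicyclo[4.1.0]heptan-2-one | O=C1CC[C@H](O[Si](C)(C)C)[C@]2(C)C[C@H]12 | intermediate
11 | [(3R,4S)-3-(4-methoxy-4-methylpentyl)-3-methyl-4-(trimethylsilyloxy)cyclohex-1-en-1-yl]oxy(trimethyl)silane | COC(C)(C)CCC[C@]1(C)C=C(O[Si](C)(C)C)CC[C@@H]1O[Si](C)(C)C | intermediate
12 | (4S,4aR,8aS)-4a,8,8-trimethyl-4-(trimethylsilyloxy)octahydronaphthalen-1(2H)-one (cis-fused) | C[Si](C)(C)O[C@H]1CCC(=O)[C@H]2C(C)(C)CCC[C@@]12C | intermediate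
13 | (4S,4aR,8aR)-4-hydroxy-4a,8,8-trimethyloctahydronaphthalen-1(2H)-one (trans-fused) | O[C@H]1CCC(=O)[C@@H]2C(C)(C)CCC[C@@]12C | intermediate
14 | (1S,4aR,8aR)-5,5,8a-trimethyldecahydronaphthalen-1-ol | O[C@H]1CCC[C@@H]2C(C)(C)CCC[C@@]12C | intermediate
15 | (4aR,8aR)-5,5,8a-trimethyloctahydronaphthalen-1(2H)-one | O=C1CCC[C@@H]2C(C)(C)CCC[C@@]12C | intermediate
16 | (4aR,8aR)-2,5,5,8a-tetramethyloctahydronaphthalen-1(2H)-one (C2 epimers) | O=C1C(C)CC[C@@H]2C(C)(C)CCC[C@@]12C | intermediate
17 | (4aR,8aR)-2,5,5,8a-tetramethyl-3,4,4a,5,6,7,8,8a-octahydronaphthalen-1-yl trifluoromethanesulfonate | O=S(=O)(OC1=C(C)CC[C@@H]2C(C)(C)CCC[C@@]12C)C(F)(F)F | intermediate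
18 | (R)-2,2-dimethyl-1,3-dioxolane-4-carbaldehyde | O=C[C@H]1COC(C)(C)O1 | starting material
19 | (S)-4-ethynyl-2,2-dimethyl-1,3-dioxolane | C#C[C@H]1COC(C)(C)O1 | intermediate
20 | (S)-4-(buta-1,3-dien-2-yl)-2,2-dimethyl-1,3-dioxolane | C=CC(=C)[C@H]1COC(C)(C)O1 | intermediate
21 | 9-{3-[(4S)-2,2-dimethyl-1,3-dioxolan-4-yl]but-3-en-1-yl}-9-borabicyclo[3.3.1]nonane | C=C(CCB1C2CCCC1CCC2)[C@H]3COC(C)(C)O3 | intermediate
22 | (4S)-2,2-dimethyl-4-{4-[(4aR,8aR)-2,5,5,8a-tetramethyl-3,4,4a,5,6,7,8,8a-octahydronaphthalen-1-yl]but-1-en-2-yl}-1,3-dioxolane | C=C(CCC1=C(C)CC[C@@H]2C(C)(C)CCC[C@@]12C)[C@H]3COC(C)(C)O3 | intermediate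
23 | (2S)-3-methylidene-5-[(4aR,8aR)-2,5,5,8a-tetramethyl-3,4,4a,5,6,7,8,8a-octahydronaphthalen-1-yl]pentane-1,2-diol | C=C(CCC1=C(C)CC[C@@H]2C(C)(C)CCC[C@@]12C)[C@@H](CO)O | intermediate
24 | (2S)-3-methylidene-5-[(4aR,8aR)-2,5,5,8a-tetramethyl-3,4,4a,5,6,7,8,8a-octahydronaphthalen-1-yl]pentane-1,2-diyl diacetate | C=C(CCC1=C(C)CC[C@@H]2C(C)(C)CCC[C@@]12C)[C@@H](COC(C)=O)OC(C)=O | target

**Step count and risks**

Total step count: 16. Longest linear sequence: 12 steps (steps 1–4, 7–11, 14–16).

Step 7 (proposed new method). The one-flask annulation may fail through ring opening at the wrong cyclopropane bond (C5–C10), slow alkyl–alkyl reductive elimination at nickel, loss of the silyl enol ether before the cation is generated, or elimination of the tertiary cation instead of ring closure. The fallback sets out from 6 and uses known steps only. In situ iodotrimethylsilane (TMSCl, NaI, MeCN, −20 °C; the hydroxyl is silylated transiently and freed on work-up) should open the cyclopropane to (3R,4S)-4-hydroxy-3-(iodomethyl)-3-methylcyclohexan-1-one F1. Giese addition of its C1 radical to methyl vinyl ketone (Bu3SnH, AIBN, benzene, 80 °C) should give (3R,4S)-4-hydroxy-3-methyl-3-(4-oxopentyl)cyclohexan-1-one F2. Aldol condensation (KOH, MeOH, 60 °C) should close ring A to (4S,4aR)-4-hydroxy-4a,8-dimethyl-3,4,4a,5,6,7-hexahydronaphthalen-1(2H)-one F3. Conjugate methylation (Me2CuLi, TMSCl, THF, −78 to 0 °C) and equilibration with NaOMe in MeOH then come back to the route at 13.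

Step 14. Oxidative addition and transmetalation at the tetrasubstituted triflate flanked by the quaternary C10 may be too slow, so that protodeboronation of the alkylborane takes over, and hydroboration of diene 20 may not be fully selective for the vinyl terminus. The fallback sets out from 17. Stille coupling with tributyl(vinyl)stannane (Pd(PPh3)4, LiCl, THF, 65 °C) should give (4aR,8aR)-2,5,5,8a-tetramethyl-1-vinyl-3,4,4a,5,6,7,8,8a-octahydronaphthalene F4. Its vinyl group is hydroborated with 9-BBN, and the borane is coupled (Pd(dppf)Cl2, K3PO4, DMF–H2O) with (R)-4-(1-bromovinyl)-2,2-dimethyl-1,3-dioxolane F5, made from alkyne 19 by bromoboration with B-bromo-9-BBN and protonolysis with AcOH. This forms C12–C13 instead of C9–C11 and comes back to the route at 22.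

Step 8. Hydrazone formation at the hindered C6 ketone may be incomplete, and the hot alkaline medium may cause partial epimerisation at C5 or dehydration of the C9 alcohol. The fallback sets out from 13. Thioketalisation (ethane-1,2-dithiol, BF3·OEt2, CH2Cl2, 0 °C) should give (4′S,4a′R,8a′R)-4a′,8′,8′-trimethyloctahydro-2′H-spiro[1,3-dithiolane-2,1′-naphthalen]-4′-ol F6. Desulfurisation with Raney nickel (EtOH, reflux) comes back to the route at 14.

Further compounds
F1 | step 7 | (3R,4S)-4-hydroxy-3-(iodomethyl)-3-methylcyclohexan-1-one | O=C1CC[C@H](O)[C@](C)(CI)C1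
F2 | step 7 | (3R,4S)-4-hydroxy-3-methyl-3-(4-oxopentyl)cyclohexan-1-one | O=C1CC[C@H](O)[C@](C)(CCCC(C)=O)C1
F3 | step 7 | (4S,4aR)-4-hydroxy-4a,8-dimethyl-3,4,4a,5,6,7-hexahydronaphthalen-1(2H)-one | O[C@H]1CCC(=O)C2=C(C)CCC[C@@]12C
F4 | step 14 | (4aR,8aR)-2,5,5,8a-tetramethyl-1-vinyl-3,4,4a,5,6,7,8,8a-octahydronaphthalene | C=CC1=C(C)CC[C@@H]2C(C)(C)CCC[C@@]12C
F5 | step 14 | (R)-4-(1-bromovinyl)-2,2-dimethyl-1,3-dioxolane | C=C(Br)[C@H]1COC(C)(C)O1
F6 | step 8 | (4′S,4a′R,8a′R)-4a′,8′,8′-trimethyloctahydro-2′H-spiro[1,3-dithiolane-2,1′-naphthalen]-4′-ol | O[C@H]1CCC3(SCCS3)[C@@H]2C(C)(C)CCC[C@@]12C
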